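The pitfall in this run was to reckon as if the dose stood in the flask from the first minute, and I nearly did.

| setting | green | red | grey |
|---|---|---|---|
| electrophile | 0.13 M | 0.13 M | 0.13 M |
| nucleophile | 0.195 M (fed, over 30 min) | 0.195 M (fed, over 30 min) | 0.195 M (fed, over 30 min) |
| free base | 0.0390 M | 0.0880 M | 0.0580 M |
| protic impurity | 0.0390 M | 0.0390 M | 0.0390 M |
| time | 40 min | 40 min | 40 min |
| remark | the fed solution adds 1.0 times the starting volume | the fed solution adds 1.0 times the starting volume | the fed solution adds 1.0 times the starting volume |

    electrophile + nucleophile → acid set free + target (k1 = 0.00482 /M/s)
    nucleophile + acid set free ⇌ protonated nucleophile, settled at all times (K2 = 25000 /M)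
    acid set free + free base ⇌ salt of the base, settled at all times (K3 = 2.17 × 10⁶ /M)
    nucleophile + protic impurity → quenched reagent (k4 = 0.0945 /M/s)

1. part of the electrophile that has reacted at the end, green
2. part of the electrophile that has reacted at the end, red
3. part of the electrophile that has reacted at the end, grey
4. what raising the concentration of free base from its lowest to its highest value here does to the part of the electrophile that has reacted (changes below 5 percentage points count as none) (no change / it rises / it falls)

I counted turnovers, since the part of the electrophile left is exp(−n), where n is the coupling's constant times the free [nucleophile], summed over time. My first count took the charge as present from the start, which gave 2.26 turnovers and 89.5% reacted. I did not believe it, because the feed lasted 30 min and added 1.0 times the starting volume, and because the protic impurity came first: its constant 0.0945 /M/s is larger than the coupling's 0.00482 /M/s, and the nucleophile's half-life against it, 3.1 min, is shorter than the feed.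

So I let the first 6.00 min of dose vanish into the quench and summed the rising [nucleophile] in the growing volume, which gave 0.316 turnovers by the end of the feed. The remaining minutes at the undiminished net charge added 0.226, which put my count at 41.8% reacted.

That was still too generous, because the coupling eats nucleophile too, 0.0353 M by the end of the feed. Subtracting it cut the tail to 0.175, so the turnover count, the coupling's constant times free [nucleophile] summed over the run, came to 0.491, or 38.8% reacted.

The last doubt was the acid set free, 0.0504 M on the starting volume. The free base binds it more strongly than the nucleophile does, its constant 2.17 × 10⁶ /M being larger than 25000 /M. Red and grey hold more base than that, but green overshoots its 0.0390 M by 0.0114 M. Letting that excess protonate nucleophile through the whole tail, I took 0.0165 turnovers off my count for green. I therefore committed to 38.8% for red and grey and 37.8% for green, a gap below 5 percentage points.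

The forecast gave 36.5% for green (34.5% to 38.5%), 37.5% for red (35.5% to 39.5%) and 37.2% for grey (35.2% to 39.2%), with no change as the trend, on the ground that “The coupling is slow, so acid released (about 0.048 M) barely exceeds the base even in green.” My red stood 1.3 points above its value.

Green, red and grey ended at 36.6%, 37.3% and 37.2%, so the base range moved the result by 0.72 points, which counts as no change. Read back, grey's result is 0.465 turnovers against my 0.491. The same count for the neighbour of grey with 0.49 M of nucleophile gives 1.08 by the end of the feed and 1.61 in all, or 80.0%, and that flask gave 75.1%. Grey had not come to rest: at 40.0 min it held 63% of its electrophile, with a half-life of 46 min by the coupling, and by 400 min the part of the electrophile reacted stood at 74.9% in green, 81.2% in grey and 89.5% in red.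

The constants used here were drawn at random within sensible limits; the run is a simulation.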